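Which flask holds the most product at 20 h, and does the same order already stand at 1.0 h? I hand you these flasks with the question as it stands:

| flask | starting material | coupling partner | free catalyst | temperature | remark | time |
|---|---|---|---|---|---|---|
| oak | 10 mM | 22 mM | 1 mM | 65 °C | run made earlier |  |
| alder | 40 mM | 22 mM | 1 mM | 105 °C | run made earlier |  |
| summer | 20 mM | 22.0 mM | 1.0 mM | 140 °C |  | 20 h |
| dusk | 20 mM | 22.0 mM | 1.0 mM | 125 °C |  | 20 h |
| midnight | 20 mM | 22.0 mM | 1.0 mM | 110 °C |  | 20 h |
| autumn | 20 mM | 22.0 mM | 1.0 mM | 90 °C |  | 20 h |
| dawn | 20 mM | 22.0 mM | 1.0 mM | 70 °C |  | 20 h |
| noon | 20 mM | 22.0 mM | 1.0 mM | 130 °C |  | 20 h |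

- oak (time / h: product / %): 50.0: 14; 96.0: 22; 144: 40; 192: 47
- alder (time / h: product / %): 5.00: 18; 10.0: 28; 15.0: 42; 20.0: 43

(standard deviation of a reading: 2 percentage points)

1. ranking by amount of product, in percent of the starting material charged, from high to low, at 20 h (summer / dusk / midnight / autumn / dawn / noon)
2. the same order at 1.0 h (summer / dusk / midnight / autumn / dawn / noon)
3. the amount of product, in percent of the starting material charged of the flask you put first, at 20 h
4. the amount of product, in percent of the starting material charged of the flask you put last, at 20 h

- for product the crystals are counted in
- as a solid, counted per litre of solution: crystals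
- the earlier runs were read with a standard deviation of 2 percentage points
- on the list of suspects stand: catalyst intermediate B <-> catalyst intermediate C; catalyst intermediate C -> free catalyst + product; starting material + free catalyst <-> catalyst intermediate A; crystals <-> product; coupling partner + catalyst intermediate A <-> catalyst intermediate B

In the oak run the product climbs about evenly while half of the charge turns into product, so I take the rate as not depending on starting material. The alder run flattens between its last two readings, so I take the rate as proportional to c(coupling partner), with the catalyst charge the same in both runs and in your flasks. Product made per hour, divided by the mean c(coupling partner) over the same time, I call the turnover constant. Oak gives 0.00125 /h over its whole run and alder 0.0783 /h over its first reading.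

It is larger in the hotter run, so I expect the hottest flask first and the coolest last at both times. Summer lies above both runs, so I commit to its place, not its height.

For dawn, a straight line through the logarithm of the constant against temperature gives 0.00209 /h, which I call the dawn turnover constant. Holding c(coupling partner) at its charge gives 0.920 mM of product by 20 h. Putting that back, the mean c(coupling partner) is 21.5 mM, and the second round gives 0.900 mM, which is 4.50% of the starting material. Leave the crystals in the flask: they are counted in the product.

The forecast gives summer > noon > dusk > midnight > autumn > dawn at 20 h and summer > noon > dusk > midnight > autumn > dawn at 1.0 h, with 98% for the first flask and 5% for the last at 20 h, a little above my dawn figure of 4.50%. Its words are: “Hotter should simply be faster unless binding collapses, which the data cannot show.”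

The flasks give summer > noon > dusk > midnight > autumn > dawn at 20 h and summer > noon > dusk > midnight > autumn > dawn at 1.0 h, with 93.8% in the first and 5.15% in the last.

    catalyst intermediate B ⇌ catalyst intermediate C (K = 0.830, k = 0.00150 /s, Ea = 119 kJ/mol, ΔH = −34.0 kJ/mol)
    catalyst intermediate C → free catalyst + product (k = 0.350 /s, Ea = 100 kJ/mol)
    starting material + free catalyst ⇌ catalyst intermediate A (K = 23.0 /M, k = 0.320 /M/s, Ea = 71.0 kJ/mol, ΔH = 1.00 kJ/mol)
    crystals ⇌ product, rate k4*(cs4 - [product]) while solid is left; crystals form when [product] > cs4 (solubility = 1.00 mM, k = 0.0330 /s)
    coupling partner + catalyst intermediate A ⇌ catalyst intermediate B (K = 100 /M, k = 0.300 /M/s, Ea = 59.0 kJ/mol, ΔH = −75.0 kJ/mol)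
    (constants at 110 °C)

Dawn stands 0.65 percentage points above my figure. The neighbour is the same dawn flask read at 3.0 d. With c(coupling partner) held at its charge, the dawn turnover constant gives 3.31 mM; putting that back gives 3.06 mM, which is 15.3% of the starting material. That flask holds 19.2%, which is 3.9 points above. In that flask catalyst intermediate B, the resting state, stands at 75.6% of the catalyst, and 77% of the starting material is still unbound.

The data stem from a simulated flask for an exercise, noise included.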